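Ring A (C1 = ring carbonyl, C2 = butanoyl-bearing carbon, C4 = quaternary carbon, C6 = bridge carbon) is cut into the C2–C3 unit, an alkoxy ynone, and the C1–C6–C5–C4 unit, a 3-ethoxycyclobutenone in which C1 and C4 are joined by a sacrificial strained acyl–C(sp3) bond. The key step exploits the alternating 1,3,5-oxygenation of ring A around quaternary C4: zerovalent nickel inserts into the temporary C1–C4 bond and stitches in the alkyne, closing ring A at its final oxidation level while C4, set earlier by desymmetrising a prochiral cyclobutane-1,3-dione, is carried over with retention. Enol ether hydrolysis and a Mannich-based methylene bridge to aspidinol finish the synthesis.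

Key step: step 7

Assumption: aspidinol (18) is bought as such; the phosphoric acid antipode used in step 4 is the one that a first run shows to deliver the (S)-enaminone.

Step 1
Reactants: 1 propanoyl chloride; 2 ethoxyethyne
Product: 4 racemic 3-ethoxy-4-methylcyclobut-2-en-1-one, via methylketene 3 (not isolated)
Conditions: Et3N, Et2O, 0 °C to rt
Reagents that add atoms: none
Why: Dehydrochlorination of 1 gives methylketene, which the electron-rich alkyne traps in a thermal ketene–alkyne [2+2] cycloaddition (ketene carbonyl carbon to the nucleophilic CH terminus of the ynol ether); the ring stereocenter forms racemic and is erased in step 2.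

Step 2
Reactants: 4 racemic 3-ethoxy-4-methylcyclobut-2-en-1-one
Product: 5 3-hydroxy-2-methylcyclobut-2-en-1-one (enol form of 2-methylcyclobutane-1,3-dione)
Conditions: 1 M aq. HCl, THF, rt
Reagents that add atoms: water, O
Why: Acid-catalysed hydrolysis of the vinylogous ester (addition of water, loss of ethanol) liberates the strongly acidic dione, isolated as its enol.

Step 3
Reactants: 5 3-hydroxy-2-methylcyclobut-2-en-1-one; 6 prenyl acetate (3-methylbut-2-en-1-yl acetate, 0.95 equiv)
Product: 7 2-methyl-2-(3-methylbut-2-en-1-yl)cyclobutane-1,3-dione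
Conditions: Pd(PPh3)4 (5 mol %), THF, 40 °C
Reagents that add atoms: none
Why: Tsuji–Trost allylation, in which the soft dione enolate attacks the unsubstituted terminus of the π-prenyl palladium complex through its central carbon and any O-prenyl ether re-ionises under the catalyst, should give the linear C-prenylated dione; its quaternary carbon is prochiral, so no stereocenter forms.

Step 4
Reactants: 7 2-methyl-2-(3-methylbut-2-en-1-yl)cyclobutane-1,3-dione; 8 4-methoxyaniline
Product: 9 (S)-3-[(4-methoxyphenyl)amino]-4-methyl-4-(3-methylbut-2-en-1-yl)cyclobut-2-en-1-one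
Conditions: TRIP [3,3'-bis(2,4,6-triisopropylphenyl)-BINOL hydrogen phosphate] (5 mol %) of the required handedness, 5 Å MS, toluene, 0 °C
Reagents that add atoms: none
Why: Chiral phosphoric acid-catalysed desymmetrising carbonyl–amine condensation, in which the catalyst hydrogen-bonds dione and aniline and selects one of the two enantiotopic carbonyls, so that dehydration to the vinylogous amide turns the prochiral quaternary carbon into the (S)-stereocenter under catalyst control.

Step 5
Reactants: 9 (S)-3-[(4-methoxyphenyl)amino]-4-methyl-4-(3-methylbut-2-en-1-yl)cyclobut-2-en-1-one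
Product: 11 (R)-3-ethoxy-4-methyl-4-(3-methylbut-2-en-1-yl)cyclobut-2-en-1-one, via O-ethyl iminium tetrafluoroborate 10 (not isolated)
Conditions: Et3O·BF4, CH2Cl2, 0 °C to rt; then H2O, THF, 0 °C
Reagents that add atoms: triethyloxonium tetrafluoroborate, CC[O+](CC)CC.F[B-](F)(F)F; water, O
Why: O-Alkylation of the vinylogous amide with Meerwein's salt and Pinner-type hydrolysis of the vinylogous imidate at its iminium carbon exchange the roles of the two oxygenated carbons (1,3-carbonyl transposition) without passing through the symmetric dione, so the quaternary center keeps its configuration (S becomes R only through the change in priorities).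

Step 6
Reactants: 2 ethoxyethyne; 12 N-methoxy-N-methylbutanamide
Product: 14 1-ethoxyhex-1-yn-3-one, via lithium ethoxyacetylide 13 (not isolated)
Conditions: n-BuLi, THF, −78 °C; then 12, −78 to 0 °C; H2O
Reagents that add atoms: none
Why: The lithium acetylide adds to the Weinreb amide and stops at the chelated tetrahedral adduct, which collapses to the ynone on aqueous quench (Weinreb ketone synthesis).

Step 7
Reactants: 11 (R)-3-ethoxy-4-methyl-4-(3-methylbut-2-en-1-yl)cyclobut-2-en-1-one; 14 1-ethoxyhex-1-yn-3-one
Product: 16 (R)-2-butanoyl-3,5-diethoxy-4-methyl-4-(3-methylbut-2-en-1-yl)cyclohexa-2,5-dien-1-one, via nickelacyclopentenone 15 (not isolated)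
Conditions: Ni(cod)2 (10 mol %), PPh3 (20 mol %), toluene, 0 °C to rt, slow addition of 14
Reagents that add atoms: none
Why: Proposed new method: zerovalent nickel should add oxidatively into the strained C1–C4 acyl–C(sp3) bond of 11 to give nickelacyclopentenone 15, whose nickel-bound, enol-ether-stabilised allylic carbon C4 adds to the electrophilic ethoxy-bearing carbon of ynone 14 (carbonickelation in the conjugate sense), after which acyl–alkenyl reductive elimination forms the C1–C2 bond. The closest known reaction type is the nickel-catalysed [4+2] benzannulation of cyclobutenones with alkynes to phenols; here both C4 substituents are carbon, so the primary adduct cannot tautomerise and the cross-conjugated 4,4-disubstituted cyclohexa-2,5-dienone is kept. Ring A is closed as a six-membered carbocycle in a formal [4+2] mode, by reductive elimination from a seven-membered nickelacycle. The C4 stereocenter is not created but transferred from 11, since oxidative addition, insertion and reductive elimination all proceed with retention at the metal-bound carbon and, at 0 °C to rt, thermal electrocyclic opening of 11 to the achiral vinylketene is out of reach. The step needs regioselective insertion, which the push–pull polarisation of 14 should secure (nucleophilic C4 to the β-carbon, acyl to the α-carbon, giving the conjugated 2-acyl vinylogous ester), and chemoselectivity over alkyne cyclotrimerisation, addressed by slow addition of 14 to a slight excess of 11.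

Step 8
Reactants: 16 (R)-2-butanoyl-3,5-diethoxy-4-methyl-4-(3-methylbut-2-en-1-yl)cyclohexa-2,5-dien-1-one
Product: 17 (R)-2-butanoyl-3,5-dihydroxy-4-methyl-4-(3-methylbut-2-en-1-yl)cyclohexa-2,5-dien-1-one
Conditions: 1 M aq. HCl, THF, rt
Reagents that add atoms: water, O
Why: Acid-catalysed hydrolysis of both vinylogous ethyl esters, under conditions meant to be too mild for cyclisation of the prenyl group onto the enol hydroxyl, should unveil the triketone, whose quaternary center carries no epimerisable hydrogen.

Step 9
Reactants: 18 aspidinol, 1-(2,6-dihydroxy-4-methoxy-3-methylphenyl)butan-1-one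
Product: 19 1-{3-[(dimethylamino)methyl]-2,6-dihydroxy-4-methoxy-5-methylphenyl}butan-1-one
Conditions: Eschenmoser's salt, CH2Cl2, rt; aq. NaHCO3 work-up
Reagents that add atoms: N,N-dimethylmethyleneiminium iodide (Eschenmoser's salt), C=[N+](C)C.[I-]
Why: Aromatic Mannich reaction of the electron-rich phloroglucinol ring with the preformed iminium ion at the only unsubstituted ring carbon.

Step 10
Reactants: 17 (R)-2-butanoyl-3,5-dihydroxy-4-methyl-4-(3-methylbut-2-en-1-yl)cyclohexa-2,5-dien-1-one; 19 1-{3-[(dimethylamino)methyl]-2,6-dihydroxy-4-methoxy-5-methylphenyl}butan-1-one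
Product: 21 CNP0219644.1, (R)-2-butanoyl-6-[(3-butanoyl-2,4-dihydroxy-6-methoxy-5-methylphenyl)methyl]-3,5-dihydroxy-4-methyl-4-(3-methylbut-2-en-1-yl)cyclohexa-2,5-dien-1-one, via ortho-quinone methide 20 (not isolated)
Conditions: 1,4-dioxane, 90 °C, N2
Reagents that add atoms: none
Why: Thermal loss of dimethylamine from the ortho-hydroxybenzylamine gives ortho-quinone methide 20, which the only C–H acidic ring carbon (C6) of triketone 17 traps in a Michael addition with rearomatisation, so the unsymmetrical methylene bridge should form without homodimers and without touching C4.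

Compound list
1 | propanoyl chloride | CCC(=O)Cl | starting material
2 | ethoxyethyne (ethoxyacetylene) | CCOC#C | starting material
3 | methylketene (prop-1-en-1-one) | CC=C=O | intermediate
4 | racemic 3-ethoxy-4-methylcyclobut-2-en-1-one | CCOC1=CC(=O)C1C | intermediate
5 | 3-hydroxy-2-methylcyclobut-2-en-1-one | CC1=C(O)CC1=O | intermediate
6 | prenyl acetate (3-methylbut-2-en-1-yl acetate) | CC(=O)OCC=C(C)C | starting material
7 | 2-methyl-2-(3-methylbut-2-en-1-yl)cyclobutane-1,3-dione | CC1(CC=C(C)C)C(=O)CC1=O | intermediate
8 | 4-methoxyaniline | COc1ccc(N)cc1 | starting material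
9 | (S)-3-[(4-methoxyphenyl)amino]-4-methyl-4-(3-methylbut-2-en-1-yl)cyclobut-2-en-1-one | O=C1C=C(Nc2ccc(OC)cc2)[C@]1(C)CC=C(C)C | intermediate
10 | (S)-N-[3-ethoxy-4-methyl-4-(3-methylbut-2-en-1-yl)cyclobut-2-en-1-ylidene]-4-methoxyanilinium tetrafluoroborate | CCOC1=CC(=[NH+]c2ccc(OC)cc2)[C@]1(C)CC=C(C)C.F[B-](F)(F)F | intermediate
11 | (R)-3-ethoxy-4-methyl-4-(3-methylbut-2-en-1-yl)cyclobut-2-en-1-one | CCOC1=CC(=O)[C@]1(C)CC=C(C)C | intermediate
12 | N-methoxy-N-methylbutanamide | CCCC(=O)N(C)OC | starting material
13 | lithium ethoxyacetylide | CCOC#C[Li] | intermediate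
14 | 1-ethoxyhex-1-yn-3-one | CCCC(=O)C#COCC | intermediate
15 | (R)-4-ethoxy-5-methyl-5-(3-methylbut-2-en-1-yl)-1-nickelacyclopent-3-en-2-one (phosphine ligands on nickel not drawn) | CCOC1=CC(=O)[Ni][C@]1(C)CC=C(C)C | intermediate
16 | (R)-2-butanoyl-3,5-diethoxy-4-methyl-4-(3-methylbut-2-en-1-yl)cyclohexa-2,5-dien-1-one | CCCC(=O)C1=C(OCC)[C@](C)(CC=C(C)C)C(OCC)=CC1=O | intermediate
17 | (R)-2-butanoyl-3,5-dihydroxy-4-methyl-4-(3-methylbut-2-en-1-yl)cyclohexa-2,5-dien-1-one | CCCC(=O)C1=C(O)[C@](C)(CC=C(C)C)C(O)=CC1=O | intermediate
18 | aspidinol, 1-(2,6-dihydroxy-4-methoxy-3-methylphenyl)butan-1-one | CCCC(=O)c1c(O)cc(OC)c(C)c1O | starting material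
19 | 1-{3-[(dimethylamino)methyl]-2,6-dihydroxy-4-methoxy-5-methylphenyl}butan-1-one | CCCC(=O)c1c(O)c(CN(C)C)c(OC)c(C)c1O | intermediate
20 | 2-butanoyl-3-hydroxy-5-methoxy-4-methyl-6-methylidenecyclohexa-2,4-dien-1-one | CCCC(=O)C1=C(O)C(C)=C(OC)C(=C)C1=O | intermediate
21 | CNP0219644.1, (R)-2-butanoyl-6-[(3-butanoyl-2,4-dihydroxy-6-methoxy-5-methylphenyl)methyl]-3,5-dihydroxy-4-methyl-4-(3-methylbut-2-en-1-yl)cyclohexa-2,5-dien-1-one | CCCC(=O)C1=C(O)[C@](C)(CC=C(C)C)C(O)=C(Cc2c(O)c(C(=O)CCC)c(O)c(C)c2OC)C1=O | target

Total step count: 10. Longest linear sequence: 8 steps (1, 2, 3, 4, 5, 7, 8, 10); steps 6 and 9 are side branches.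

Steps most likely to fail

Step 7 (proposed new method). The alkyne may insert with the opposite orientation, cyclotrimerisation of the ynone may outrun C–C oxidative addition, or leakage through a decomplexed achiral vinylketene may erode the enantiomeric purity. The fallback uses known chemistry only, sets out from aspidinol 18 and comes back at 17. O-Demethylation of 18 with BBr3 (CH2Cl2, −78 to 0 °C) should give 1-(2,4,6-trihydroxy-3-methylphenyl)butan-1-one F1. Alkylative dearomatisation of F1 with prenyl bromide and NaOMe in MeOH at 0 °C, with C-alkylation at the methyl-bearing ring carbon, should give the racemic triketone F2. Preparative HPLC on a chiral stationary phase then separates 17 from its (S)-enantiomer F3, and 17 enters step 10.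

Step 5. Water may attack the ethoxy-bearing carbon of iminium salt 10 and return 9, or 11 may hydrolyse further to the achiral dione 7 with loss of the stereochemical information. The fallback sets out from 7 and comes back at 17; it keeps nitrogen as the masked C5 oxygen and drops the transposition. Step 4 run with the other enantiomer of TRIP should give the antipodal enaminone (R)-3-[(4-methoxyphenyl)amino]-4-methyl-4-(3-methylbut-2-en-1-yl)cyclobut-2-en-1-one F4. Boc2O and DMAP (MeCN, rt) should give the N-Boc enaminone F5. Under the step 7 conditions, nickel now cleaves the bond between the ketone carbon and the quaternary carbon of F5 and inserts 14, which should give the 5-[N-Boc-(4-methoxyphenyl)amino] analogue of 16, F6, with the configuration the target needs. 1 M aq. HCl in THF then hydrolyses the ethyl enol ether and the N-Boc enamine of F6 to 17.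

Step 4. The catalyst may discriminate poorly between the enantiotopic carbonyls, since methyl and prenyl differ little in size, or the amine may open the strained dione by retro-Claisen cleavage. The fallback sets out from 7 and comes back at 11. Condensation of 7 with (S)-1-phenylethylamine (toluene, MgSO4, rt) gives the diastereomeric enaminones (S)-4-methyl-4-(3-methylbut-2-en-1-yl)-3-{[(S)-1-phenylethyl]amino}cyclobut-2-en-1-one F7 and its (R)-ring epimer F8, which are separated by chromatography or crystallisation. F7 under the step 5 conditions (Et3O·BF4, then water) releases the auxiliary amine and gives 11. F8 is hydrolysed back to 7 with aqueous HCl and recycled.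

Further compounds
F1 | step 7 | 1-(2,4,6-trihydroxy-3-methylphenyl)butan-1-one | CCCC(=O)c1c(O)cc(O)c(C)c1O
F2 | step 7 | racemic 2-butanoyl-3,5-dihydroxy-4-methyl-4-(3-methylbut-2-en-1-yl)cyclohexa-2,5-dien-1-one | CCCC(=O)C1=C(O)C(C)(CC=C(C)C)C(O)=CC1=O
F3 | step 7 | (S)-2-butanoyl-3,5-dihydroxy-4-methyl-4-(3-methylbut-2-en-1-yl)cyclohexa-2,5-dien-1-one | CCCC(=O)C1=C(O)[C@@](C)(CC=C(C)C)C(O)=CC1=O
F4 | step 5 | (R)-3-[(4-methoxyphenyl)amino]-4-methyl-4-(3-methylbut-2-en-1-yl)cyclobut-2-en-1-one | O=C1C=C(Nc2ccc(OC)cc2)[C@@]1(C)CC=C(C)C
F5 | step 5 | tert-butyl (4-methoxyphenyl)[(R)-4-methyl-4-(3-methylbut-2-en-1-yl)-3-oxocyclobut-1-en-1-yl]carbamate | O=C1C=C(N(C(=O)OC(C)(C)C)c2ccc(OC)cc2)[C@@]1(C)CC=C(C)C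
F6 | step 5 | tert-butyl [(R)-4-butanoyl-5-ethoxy-6-methyl-6-(3-methylbut-2-en-1-yl)-3-oxocyclohexa-1,4-dien-1-yl](4-methoxyphenyl)carbamate | CCCC(=O)C1=C(OCC)[C@](C)(CC=C(C)C)C(N(C(=O)OC(C)(C)C)c2ccc(OC)cc2)=CC1=O
F7 | step 4 | (S)-4-methyl-4-(3-methylbut-2-en-1-yl)-3-{[(S)-1-phenylethyl]amino}cyclobut-2-en-1-one | O=C1C=C(N[C@@H](C)c2ccccc2)[C@]1(C)CC=C(C)C
F8 | step 4 | (R)-4-methyl-4-(3-methylbut-2-en-1-yl)-3-{[(S)-1-phenylethyl]amino}cyclobut-2-en-1-one | O=C1C=C(N[C@@H](C)c2ccccc2)[C@@]1(C)CC=C(C)C
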